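Assumption: the SMILES is read as (5R) at the carbinol carbon with all three chain alkenes E; LiN(i-Pr)2 and lithium 2,2,6,6-tetramethylpiperidide (LiTMP) are used as purchased reagents.

## Retrosynthetic overview

1. Target 25 ⇐ bis-TIPS ether 24 by fluoride desilylation (last step).
2. Key disconnection C5–C6, which also sets C5: (S)-α-lithiated carbamate 21 (the carbinol carbon used as a carbanion, from 20 with s-BuLi/(−)-sparteine) + alkenyl boronic ester 13, then 1,2-metallate shift and C–B oxidation.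
3. 20 ⇐ but-3-ynyl carbamate 15 (carboalumination) + benzylic bromide 18 (from 2,6-dimethylhydroquinone 16).
4. 13 ⇐ enyne 12 (methylboration) ⇐ 3-methylfuran 8 + allylic bromide 7 ⇐ 6-methylhept-5-en-2-one 1.
5. Rings: none is formed; the benzene ring (16) and the furan (8) are bought.

## Route

Step 1
Reactants: 1 6-methylhept-5-en-2-one
Product: 5 6-methylhept-5-en-1-yne, via lithium enolate 2 (not isolated), via enol diethyl phosphate 3 (not isolated), via lithium acetylide 4 (not isolated)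
Conditions: LiN(i-Pr)2 (1.1 equiv), THF, −78 °C; ClP(O)(OEt)2, −78 °C → rt; LiN(i-Pr)2 (2.3 equiv), THF, −78 °C → rt; H2O
Reagents that add atoms: none
Why: Kinetic enolisation at the methyl group, O-phosphorylation and twofold base-induced elimination (Negishi conversion of a methyl ketone into a terminal alkyne via the enol phosphate) give the alkyne, with no stereocentre involved and the trisubstituted alkene inert.

Step 2
Reactants: 5 6-methylhept-5-en-1-yne
Product: 6 (2E)-2-methylhept-2-en-6-yn-1-ol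
Conditions: SeO2 (0.2 equiv), t-BuOOH (3 equiv), salicylic acid (0.1 equiv), CH2Cl2, rt
Reagents that add atoms: tert-butyl hydroperoxide CC(C)(C)OO (its oxygen is delivered through catalytic selenium dioxide O=[Se]=O)
Why: Riley allylic oxidation under Sharpless catalytic conditions (ene reaction, then [2,3]-sigmatropic shift) attacks the (E)-methyl group of the trisubstituted alkene selectively, fixing the E geometry of the future C10=C11 bond and leaving the alkyne alone.

Step 3
Reactants: 6 (2E)-2-methylhept-2-en-6-yn-1-ol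
Product: 7 (5E)-7-bromo-6-methylhept-5-en-1-yne
Conditions: PBr3 (0.4 equiv), Et2O, 0 °C
Reagents that add atoms: phosphorus tribromide BrP(Br)Br
Why: SN2 displacement of the phosphite ester of a primary allylic alcohol by bromide at 0 °C proceeds without allylic transposition or loss of E geometry.

Step 4
Reactants: 7 (5E)-7-bromo-6-methylhept-5-en-1-yne; 8 3-methylfuran
Product: 12 4-methyl-2-[(2E)-2-methylhept-2-en-6-yn-1-yl]furan, via (4-methylfuran-2-yl)lithium 9 (not isolated), via lithium acetylide of the bromide 10 (not isolated), via lithium acetylide of the product 11 (not isolated)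
Conditions: 8 (3 equiv), LiTMP (2.2 equiv), THF, −78 → 0 °C; then 7, −78 °C → rt; H2O
Reagents that add atoms: none
Why: The bulky amide is expected to remove the less hindered C5–H of 3-methylfuran (sterically controlled α-lithiation of a furan, by analogy with 3-methylthiophene), and 9 alkylates the primary allylic bromide by SN2 with retention of alkene geometry; one equivalent of 9 is consumed by the alkyne C–H, whose lithium acetylide does not alkylate in THF without polar additives.

Step 5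
Reactants: 12 4-methyl-2-[(2E)-2-methylhept-2-en-6-yn-1-yl]furan
Product: 13 2-[(1E,5E)-2,6-dimethyl-7-(4-methylfuran-2-yl)hepta-1,5-dien-1-yl]-4,4,5,5-tetramethyl-1,3,2-dioxaborolane
Conditions: CuCl (10 mol %), Xantphos (10 mol %), NaOt-Bu (1.5 equiv), B2pin2 (1.3 equiv), MeI (3 equiv), THF, rt
Reagents that add atoms: bis(pinacolato)diboron CC1(C)OB(OC1(C)C)B1OC(C)(C)C(C)(C)O1; iodomethane CI
Why: Copper-catalysed carboboration of a terminal alkyne: syn-borylcupration puts boron on the terminal carbon and the alkenylcopper is methylated with retention, so methyl and boron end up cis and the (E)-2-methylalkenyl boronic ester results.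

Step 6
Reactants: 14 but-3-yn-1-ol
Product: 15 but-3-yn-1-yl N,N-di(propan-2-yl)carbamate
Conditions: i-Pr2NC(O)Cl, Et3N, CH2Cl2, reflux
Reagents that add atoms: N,N-diisopropylcarbamoyl chloride CC(C)N(C(C)C)C(Cl)=O
Why: O-Carbamoylation of the primary alcohol (Hoppe carbamate formation) installs the group that later directs and stabilises α-lithiation; Et3N does not touch the alkyne C–H.

Step 7
Reactants: 16 2,6-dimethylbenzene-1,4-diol
Product: 17 2,6-dimethyl-1,4-bis[(triisopropylsilyl)oxy]benzene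
Conditions: TIPSOTf (2.4 equiv), 2,6-lutidine, CH2Cl2, 0 °C → rt
Reagents that add atoms: triisopropylsilyl trifluoromethanesulfonate CC(C)[Si](C(C)C)(C(C)C)OS(=O)(=O)C(F)(F)F
Why: The silyl triflate with a hindered pyridine base silylates both phenols, including the one flanked by two methyl groups; aryl TIPS ethers are poor directing groups for lithiation and should survive the later steps.

Step 8
Reactants: 17 2,6-dimethyl-1,4-bis[(triisopropylsilyl)oxy]benzene
Product: 18 2-(bromomethyl)-6-methyl-1,4-bis[(triisopropylsilyl)oxy]benzene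
Conditions: NBS (1.0 equiv), AIBN (5 mol %), PhCF3, 80 °C
Reagents that add atoms: N-bromosuccinimide O=C1CCC(=O)N1Br
Why: Wohl–Ziegler radical bromination at one of the two symmetry-equivalent benzylic methyl groups; one equivalent of NBS in a non-polar solvent and the bulky silyloxy groups disfavour ring bromination, and the monobromide is separated from recovered 17 and dibromide.

Step 9
Reactants: 15 but-3-yn-1-yl N,N-di(propan-2-yl)carbamate; 18 2-(bromomethyl)-6-methyl-1,4-bis[(triisopropylsilyl)oxy]benzene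
Product: 20 (3E)-3-methyl-5-{3-methyl-2,5-bis[(triisopropylsilyl)oxy]phenyl}pent-3-en-1-yl N,N-di(propan-2-yl)carbamate, via (E)-alkenyldimethylalane 19 (not isolated)
Conditions: 15 (1.5 equiv), Me3Al (2.5 equiv), Cp2ZrCl2 (0.2 equiv), CH2Cl2, 0 °C → rt; volatiles removed; then 18 (1.0 equiv), Pd(PPh3)4 (5 mol %), THF, rt
Reagents that add atoms: trimethylaluminium C[Al](C)C
Why: Negishi zirconium-catalysed carboalumination adds methyl and aluminium syn across the alkyne with methyl on the internal carbon, and the (E)-alkenylalane is cross-coupled with the benzylic bromide under Pd(PPh3)4 catalysis (Negishi coupling) with retention, which sets the (2E)-trisubstituted alkene.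

Step 10
Reactants: 20 (3E)-3-methyl-5-{3-methyl-2,5-bis[(triisopropylsilyl)oxy]phenyl}pent-3-en-1-yl N,N-di(propan-2-yl)carbamate; 13 2-[(1E,5E)-2,6-dimethyl-7-(4-methylfuran-2-yl)hepta-1,5-dien-1-yl]-4,4,5,5-tetramethyl-1,3,2-dioxaborolane
Product: 24 (2E,5R,6E,10E)-3,7,11-trimethyl-12-(4-methylfuran-2-yl)-1-{3-methyl-2,5-bis[(triisopropylsilyl)oxy]phenyl}dodeca-2,6,10-trien-5-ol, via (S)-lithiated carbamate 21 (not isolated), via lithium boronate complex 22 (not isolated), via (R)-allylic boronic ester 23 (not isolated)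
Conditions: 20 (1.3 equiv), sec-butyllithium (1.25 equiv), (−)-sparteine (1.3 equiv), Et2O, −78 °C, 5 h; 13 (1.0 equiv), −78 °C, 1 h; MgBr2·OEt2, −78 → 35 °C; then NaBO3·4H2O, THF/H2O, rt
Reagents that add atoms: sodium perborate tetrahydrate (NaBO3·4H2O) [Na+].[Na+].O[B-]1(O)OO[B-](O)(O)OO1.O.O.O.O.O.O
Why: sec-Butyllithium/(−)-sparteine removes the pro-S α-proton of the carbamate (Hoppe asymmetric deprotonation), so the future carbinol carbon reacts as a configurationally stable α-oxygenated carbanion instead of as a carbonyl electrophile; it is borylated by the alkenyl boronic ester with retention, the alkenyl group migrates from boron to carbon with inversion and loss of the carbamate (Aggarwal lithiation–borylation, a Matteson-type 1,2-metallate rearrangement that joins two carbon nucleophiles), and stereoretentive C–B oxidation gives the (5R)-allylic alcohol with both alkene geometries intact.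

Step 11
Reactants: 24 (2E,5R,6E,10E)-3,7,11-trimethyl-12-(4-methylfuran-2-yl)-1-{3-methyl-2,5-bis[(triisopropylsilyl)oxy]phenyl}dodeca-2,6,10-trien-5-ol
Product: 25 2-[(2E,5R,6E,10E)-5-hydroxy-3,7,11-trimethyl-12-(4-methylfuran-2-yl)dodeca-2,6,10-trien-1-yl]-6-methylbenzene-1,4-diol
Conditions: Bu4NF (3 equiv), AcOH (3 equiv), degassed THF, 0 °C, argon
Reagents that add atoms: none
Why: Fluoride cleaves both aryl silyl ethers (desilylation driven by Si–F bond formation) while the acetic acid buffer keeps the hydroquinone protonated, avoiding air oxidation and leaving the allylic alcohol, the furan, the alkenes and the C5 stereocentre untouched.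

## Compound list

1 | 6-methylhept-5-en-2-one | CC(=O)CCC=C(C)C | starting material
2 | lithium 6-methylhepta-1,5-dien-2-olate | [Li+].[O-]C(=C)CCC=C(C)C | intermediate (not isolated)
3 | diethyl 6-methylhepta-1,5-dien-2-yl phosphate | C=C(CCC=C(C)C)OP(=O)(OCC)OCC | intermediate (not isolated)
4 | (6-methylhept-5-en-1-yn-1-yl)lithium | [Li]C#CCCC=C(C)C | intermediate (not isolated)
5 | 6-methylhept-5-en-1-yne | C#CCCC=C(C)C | intermediate
6 | (2E)-2-methylhept-2-en-6-yn-1-ol | C#CCC/C=C(\C)CO | intermediate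
7 | (5E)-7-bromo-6-methylhept-5-en-1-yne | C#CCC/C=C(\C)CBr | intermediate
8 | 3-methylfuran | Cc1ccoc1 | starting material
9 | (4-methylfuran-2-yl)lithium | [Li]c1cc(C)co1 | intermediate (not isolated)
10 | [(5E)-7-bromo-6-methylhept-5-en-1-yn-1-yl]lithium | [Li]C#CCC/C=C(\C)CBr | intermediate (not isolated)
11 | [(5E)-6-methyl-7-(4-methylfuran-2-yl)hept-5-en-1-yn-1-yl]lithium | [Li]C#CCC/C=C(\C)Cc1cc(C)co1 | intermediate (not isolated)
12 | 4-methyl-2-[(2E)-2-methylhept-2-en-6-yn-1-yl]furan | C#CCC/C=C(\C)Cc1cc(C)co1 | intermediate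
13 | 2-[(1E,5E)-2,6-dimethyl-7-(4-methylfuran-2-yl)hepta-1,5-dien-1-yl]-4,4,5,5-tetramethyl-1,3,2-dioxaborolane | C/C(=C\B1OC(C)(C)C(C)(C)O1)CC/C=C(\C)Cc1cc(C)co1 | intermediate
14 | but-3-yn-1-ol | C#CCCO | starting material
15 | but-3-yn-1-yl N,N-di(propan-2-yl)carbamate | C#CCCOC(=O)N(C(C)C)C(C)C | intermediate
16 | 2,6-dimethylbenzene-1,4-diol | Cc1cc(O)cc(C)c1O | starting material
17 | 2,6-dimethyl-1,4-bis[(triisopropylsilyl)oxy]benzene | Cc1cc(O[Si](C(C)C)(C(C)C)C(C)C)cc(C)c1O[Si](C(C)C)(C(C)C)C(C)C | intermediate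
18 | 2-(bromomethyl)-6-methyl-1,4-bis[(triisopropylsilyl)oxy]benzene | BrCc1cc(O[Si](C(C)C)(C(C)C)C(C)C)cc(C)c1O[Si](C(C)C)(C(C)C)C(C)C | intermediate
19 | [(1E)-4-(diisopropylcarbamoyloxy)-2-methylbut-1-en-1-yl]dimethylalumane | C[Al](C)/C=C(\C)CCOC(=O)N(C(C)C)C(C)C | intermediate (not isolated)
20 | (3E)-3-methyl-5-{3-methyl-2,5-bis[(triisopropylsilyl)oxy]phenyl}pent-3-en-1-yl N,N-di(propan-2-yl)carbamate | CC(C)N(C(C)C)C(=O)OCC/C(C)=C/Cc1cc(O[Si](C(C)C)(C(C)C)C(C)C)cc(C)c1O[Si](C(C)C)(C(C)C)C(C)C | intermediate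
21 | [(1S,3E)-1-(diisopropylcarbamoyloxy)-3-methyl-5-{3-methyl-2,5-bis[(triisopropylsilyl)oxy]phenyl}pent-3-en-1-yl]lithium | [Li][C@H](OC(=O)N(C(C)C)C(C)C)C/C(C)=C/Cc1cc(O[Si](C(C)C)(C(C)C)C(C)C)cc(C)c1O[Si](C(C)C)(C(C)C)C(C)C | intermediate (not isolated)
22 | lithium boronate complex: boron of 13 bonded additionally to the (S)-carbamoyloxy carbon of 21 | [Li+].CC(C)N(C(C)C)C(=O)O[C@H](C/C(C)=C/Cc1cc(O[Si](C(C)C)(C(C)C)C(C)C)cc(C)c1O[Si](C(C)C)(C(C)C)C(C)C)[B-]2(OC(C)(C)C(C)(C)O2)/C=C(\C)CC/C=C(\C)Cc1cc(C)co1 | intermediate (not isolated)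
23 | 4,4,5,5-tetramethyl-2-[(2E,5R,6E,10E)-3,7,11-trimethyl-12-(4-methylfuran-2-yl)-1-{3-methyl-2,5-bis[(triisopropylsilyl)oxy]phenyl}dodeca-2,6,10-trien-5-yl]-1,3,2-dioxaborolane | C/C(=C\[C@H](B1OC(C)(C)C(C)(C)O1)C/C(C)=C/Cc1cc(O[Si](C(C)C)(C(C)C)C(C)C)cc(C)c1O[Si](C(C)C)(C(C)C)C(C)C)CC/C=C(\C)Cc1cc(C)co1 | intermediate (not isolated)
24 | (2E,5R,6E,10E)-3,7,11-trimethyl-12-(4-methylfuran-2-yl)-1-{3-methyl-2,5-bis[(triisopropylsilyl)oxy]phenyl}dodeca-2,6,10-trien-5-ol | C/C(=C\[C@H](O)C/C(C)=C/Cc1cc(O[Si](C(C)C)(C(C)C)C(C)C)cc(C)c1O[Si](C(C)C)(C(C)C)C(C)C)CC/C=C(\C)Cc1cc(C)co1 | intermediate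
25 | 2-[(2E,5R,6E,10E)-5-hydroxy-3,7,11-trimethyl-12-(4-methylfuran-2-yl)dodeca-2,6,10-trien-1-yl]-6-methylbenzene-1,4-diol | C/C(=C\[C@H](O)C/C(C)=C/Cc1cc(O)cc(C)c1O)CC/C=C(\C)Cc1cc(C)co1 | target

## Step count and risks

Total step count: 11. Longest linear sequence: 7 (steps 1, 2, 3, 4, 5, 10, 11).

**Step 10 (highest risk).** sec-Butyllithium may also attack the doubly activated ArCH2–CH= position or a ring C–H next to a silyloxy group of 20, and the enantiomer ratio depends on clean α-lithiation. The fallback sets out from 15 and comes back at 24; it joins the carbanion and the boronic ester before the arene is attached. Alkyne 15 is C-silylated (n-BuLi, Me3SiCl, THF, −78 °C) to 4-(trimethylsilyl)but-3-yn-1-yl N,N-di(propan-2-yl)carbamate F1. Lithiation with sec-butyllithium/(−)-sparteine gives its (S)-α-lithio derivative F2, which adds to 13 to give the lithium boronate complex F3. This rearranges (MgBr2·OEt2) to the (R)-allylic boronic ester F4, and NaBO3·4H2O oxidation gives (4R,5E,9E)-6,10-dimethyl-11-(4-methylfuran-2-yl)-1-(trimethylsilyl)undeca-5,9-dien-1-yn-4-ol F5. K2CO3 in MeOH gives (4R,5E,9E)-6,10-dimethyl-11-(4-methylfuran-2-yl)undeca-5,9-dien-1-yn-4-ol F6. Carboalumination of this homopropargylic alcohol (Me3Al, Cp2ZrCl2, CH2Cl2) gives the alkenylalane aluminium alkoxide F7, which is coupled with 18 under Pd(PPh3)4 in THF and, after aqueous work-up, returns 24.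

**Step 4.** The C5 versus C2 selectivity of the metalation of 3-methylfuran is the least certain point outside the key step, and excess furyllithium is needed because of the alkyne C–H. The fallback sets out from 8 and comes back at 12. Sterically controlled C–H borylation of 8 (B2pin2, [Ir(OMe)(cod)]2, dtbpy, hexane, rt) gives 4,4,5,5-tetramethyl-2-(4-methylfuran-2-yl)-1,3,2-dioxaborolane F8. Suzuki–Miyaura coupling of F8 with 7 (Pd(PPh3)4, K3PO4, THF/H2O, 50 °C) attacks the CH2 terminus of the allyl unit, tolerates the free alkyne and gives 12.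

**Step 5.** The copper-catalysed methylboration of an alkyl-substituted terminal alkyne may suffer from copper acetylide formation or imperfect regioselectivity. The fallback sets out from 12 and comes back at 13. Zirconium-catalysed carboalumination (Me3Al, Cp2ZrCl2, CH2Cl2) gives dimethyl[(1E,5E)-2,6-dimethyl-7-(4-methylfuran-2-yl)hepta-1,5-dien-1-yl]alumane F9. Iodinolysis (I2, THF, −30 °C) gives 2-[(2E,6E)-7-iodo-2,6-dimethylhepta-2,6-dien-1-yl]-4-methylfuran F10. Miyaura borylation (B2pin2, PdCl2(PPh3)2, PPh3, KOPh, toluene, 50 °C) then gives 13 with retention of geometry.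

## Further compounds

F1 | step 10 | 4-(trimethylsilyl)but-3-yn-1-yl N,N-di(propan-2-yl)carbamate | C[Si](C)(C)C#CCCOC(=O)N(C(C)C)C(C)C
F2 | step 10 | [(1S)-1-(diisopropylcarbamoyloxy)-4-(trimethylsilyl)but-3-yn-1-yl]lithium | [Li][C@H](OC(=O)N(C(C)C)C(C)C)CC#C[Si](C)(C)C
F3 | step 10 | lithium boronate complex of F2 and 13 | [Li+].CC(C)N(C(C)C)C(=O)O[C@H](CC#C[Si](C)(C)C)[B-]1(OC(C)(C)C(C)(C)O1)/C=C(\C)CC/C=C(\C)Cc1cc(C)co1
F4 | step 10 | 4,4,5,5-tetramethyl-2-[(4R,5E,9E)-6,10-dimethyl-11-(4-methylfuran-2-yl)-1-(trimethylsilyl)undeca-5,9-dien-1-yn-4-yl]-1,3,2-dioxaborolane | C/C(=C\[C@H](B1OC(C)(C)C(C)(C)O1)CC#C[Si](C)(C)C)CC/C=C(\C)Cc1cc(C)co1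
F5 | step 10 | (4R,5E,9E)-6,10-dimethyl-11-(4-methylfuran-2-yl)-1-(trimethylsilyl)undeca-5,9-dien-1-yn-4-ol | C/C(=C\[C@H](O)CC#C[Si](C)(C)C)CC/C=C(\C)Cc1cc(C)co1
F6 | step 10 | (4R,5E,9E)-6,10-dimethyl-11-(4-methylfuran-2-yl)undeca-5,9-dien-1-yn-4-ol | C/C(=C\[C@H](O)CC#C)CC/C=C(\C)Cc1cc(C)co1
F7 | step 10 | dimethylaluminium alkoxide of the (1E)-alkenyldimethylalane from carboalumination of F6 | C/C(=C\[C@H](O[Al](C)C)C/C(C)=C/[Al](C)C)CC/C=C(\C)Cc1cc(C)co1
F8 | step 4 | 4,4,5,5-tetramethyl-2-(4-methylfuran-2-yl)-1,3,2-dioxaborolane | Cc1coc(B2OC(C)(C)C(C)(C)O2)c1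
F9 | step 5 | dimethyl[(1E,5E)-2,6-dimethyl-7-(4-methylfuran-2-yl)hepta-1,5-dien-1-yl]alumane | C[Al](C)/C=C(\C)CC/C=C(\C)Cc1cc(C)co1
F10 | step 5 | 2-[(2E,6E)-7-iodo-2,6-dimethylhepta-2,6-dien-1-yl]-4-methylfuran | I/C=C(\C)CC/C=C(\C)Cc1cc(C)co1
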